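**Retrosynthetic overview**
1. Target 23 comes from the 5'-benzyl ether 22 by hydrogenolysis.
2. The pyranone C ring of 22 is cut at O1–C8a and C4–C4a. These two bonds sit on neighbouring A-ring carbons, and C5, next to C4a, carries a methoxyl. That is the footprint of 3,5-dimethoxybenzyne 19 (from silyl triflate 6) reacting with the enolate oxygen and ester carbon of α-methoxy β-keto ester 18 (the O1–C2=C3–C4 unit).
3. Silyl triflate 6 comes from 3,5-dimethoxyphenol 1 by ortho-bromination, retro-Brook shift and triflation. Keto ester 18 comes from 2,4-dimethoxybenzaldehyde 7 by Dakin oxidation, benzylation, bromination, Weinreb acylation with 12 and carbomethoxylation with 16.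
4. Ring order: the A and B rings are bought; the C ring is the only ring made and is closed in the aryne annulation.

Key step: step 8

Remark: the target is a planar flavone without stereocentres, so no stereocontrol is needed; keto ester 18 has one enolisable stereocentre, is used as the racemate, and loses it in step 8.

**Route**

Step 1
Reactants: 1 3,5-dimethoxyphenol
Product: 2 2-bromo-3,5-dimethoxyphenol
Conditions: NBS (1.0 equiv), CH2Cl2, −78 °C → rt
Reagents that add atoms: N-bromosuccinimide, O=C1CCC(=O)N1Br
Why: Electrophilic aromatic bromination of an activated phenol; in CH2Cl2 at low temperature NBS should go to C2, ortho to the hydroxyl and para to the 5-methoxyl, and any 4-bromo isomer should be removable by chromatography.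

Step 2
Reactants: 2 2-bromo-3,5-dimethoxyphenol
Product: 6 3,5-dimethoxy-2-(trimethylsilyl)phenyl trifluoromethanesulfonate, via aryl trimethylsilyl ether 3 (not isolated), via aryllithium 4 (not isolated), via lithium phenolate 5 (not isolated)
Conditions: HMDS, THF, 70 °C; concentrate; n-BuLi, THF, −100 → −80 °C; Tf2O, −100 °C → rt
Reagents that add atoms: hexamethyldisilazane, C[Si](C)(C)N[Si](C)(C)C; trifluoromethanesulfonic anhydride, O=S(=O)(OS(=O)(=O)C(F)(F)F)C(F)(F)F
Why: O-silylation, bromine–lithium exchange and 1,3 O→C silyl shift (retro-Brook rearrangement, driven by formation of the lithium phenolate), then O-triflation, is the standard sequence to ortho-silylaryl triflates.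

Step 3
Reactants: 7 2,4-dimethoxybenzaldehyde
Product: 9 2,4-dimethoxyphenol, via 2,4-dimethoxyphenyl formate 8 (not isolated)
Conditions: mCPBA, CH2Cl2, 0 °C → rt; then cat. K2CO3, MeOH, rt
Reagents that add atoms: meta-chloroperoxybenzoic acid, OOC(=O)c1cccc(Cl)c1
Why: Baeyer–Villiger (Dakin-type) oxidation, in which the electron-rich aryl group migrates in the Criegee intermediate to give the aryl formate, which is methanolysed to the phenol.

Step 4
Reactants: 9 2,4-dimethoxyphenol
Product: 10 1-(benzyloxy)-2,4-dimethoxybenzene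
Conditions: BnBr, K2CO3, DMF, rt
Reagents that add atoms: benzyl bromide, BrCc1ccccc1
Why: Williamson ether synthesis, SN2 attack of the phenoxide on benzyl bromide.

Step 5
Reactants: 10 1-(benzyloxy)-2,4-dimethoxybenzene
Product: 11 1-(benzyloxy)-5-bromo-2,4-dimethoxybenzene
Conditions: NBS, MeCN, 0 °C → rt, dark
Reagents that add atoms: N-bromosuccinimide, O=C1CCC(=O)N1Br
Why: Electrophilic aromatic bromination with NBS in acetonitrile should go to C5, para to the 2-methoxyl and ortho to the 4-methoxyl, since the only other doubly activated position (C3) is flanked by two methoxyls.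

Step 6
Reactants: 11 1-(benzyloxy)-5-bromo-2,4-dimethoxybenzene; 12 N,2-dimethoxy-N-methylacetamide
Product: 15 1-[5-(benzyloxy)-2,4-dimethoxyphenyl]-2-methoxyethan-1-one, via aryllithium 13 (not isolated), via lithium hemiaminal alkoxide 14 (not isolated)
Conditions: n-BuLi, THF, −78 °C; then 12, −78 → 0 °C; 1 M HCl
Reagents that add atoms: none
Why: Bromine–lithium exchange followed by Weinreb ketone synthesis; the chelated tetrahedral adduct 14 should persist until the acidic quench, which prevents over-addition.

Step 7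
Reactants: 15 1-[5-(benzyloxy)-2,4-dimethoxyphenyl]-2-methoxyethan-1-one; 16 dimethyl carbonate
Product: 18 methyl 3-[5-(benzyloxy)-2,4-dimethoxyphenyl]-2-methoxy-3-oxopropanoate (racemic), via sodium enolate 17 (not isolated)
Conditions: NaH (2.5 equiv), 16 (excess), THF, reflux; then aq. HCl, 0 °C
Reagents that add atoms: none
Why: Crossed Claisen condensation (carbomethoxylation) of the ketone enolate with dimethyl carbonate, driven by deprotonation of the product to its stabilised enolate 17; the new stereocentre is enolisable and is obtained racemic.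

Step 8
Reactants: 6 3,5-dimethoxy-2-(trimethylsilyl)phenyl trifluoromethanesulfonate; 18 methyl 3-[5-(benzyloxy)-2,4-dimethoxyphenyl]-2-methoxy-3-oxopropanoate
Product: 22 2-[5-(benzyloxy)-2,4-dimethoxyphenyl]-3,5,7-trimethoxy-4H-chromen-4-one (5'-O-benzyl-3,5,7,2',4'-pentamethoxyflavone), via 3,5-dimethoxybenzyne 19 (not isolated), via caesium enolate 20 (not isolated), via aryl anion 21 (not isolated)
Conditions: 18 pre-stirred with CsF (4 equiv), THF, 65 °C; 6 (1.5 equiv) added slowly
Reagents that add atoms: none
Why: Proposed new method: fluoride deprotonates 18 to the chelated enolate 20 (O⁻ and CO2Me cis; formally E because the α-methoxyl outranks the ester) and desilylates 6 to aryne 19; the enolate oxygen should add to the aryne carbon meta to the flanking methoxyl, because the distortion caused by that methoxyl makes this terminus the more electrophilic one and leaves the aryl anion 21 ortho to the inductively stabilising methoxyl. The aryl anion then attacks the ester carbonyl held cis on the enol ether double bond (6-exo-trig addition–elimination with loss of methoxide), which closes the pyranone ring and forms O1–C8a and C4–C4a. The closest known reactions are the fluoride-mediated annulation of arynes with methyl salicylates to xanthones (the same O-arylation/acyl substitution sequence with a phenoxide in place of the enolate) and the aryne acyl-alkylation of β-keto esters. No stereocentre is formed. The step needs O- over C-arylation of the enolate and one aryne regiochemistry: the fully substituted, methoxy-bearing α-carbon and the loosely paired caesium enolate should favour attack through oxygen, the methoxyl next to the aryne secures the 5,7-dimethoxy pattern, and THF offers no acidic C–H, so the aryl anion should last long enough to acylate.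

Step 9
Reactants: 22 2-[5-(benzyloxy)-2,4-dimethoxyphenyl]-3,5,7-trimethoxy-4H-chromen-4-one
Product: 23 2-(5-hydroxy-2,4-dimethoxyphenyl)-3,5,7-trimethoxy-4H-chromen-4-one (5'-hydroxy-3,5,7,2',4'-pentamethoxyflavone)
Conditions: H2 (1 atm), 10% Pd/C, EtOAc–MeOH, rt
Reagents that add atoms: none
Why: Catalytic hydrogenolysis of the benzyl aryl ether; the tetrasubstituted C2=C3 bond of the chromone (a vinylogous ester) and the aryl methyl ethers should be inert at 1 atm and room temperature.

**Compound list**
1 | 3,5-dimethoxyphenol | COc1cc(O)cc(OC)c1 | starting material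
2 | 2-bromo-3,5-dimethoxyphenol | COc1cc(O)c(Br)c(OC)c1 | intermediate
3 | (2-bromo-3,5-dimethoxyphenoxy)trimethylsilane | COc1cc(O[Si](C)(C)C)c(Br)c(OC)c1 | intermediate
4 | [2,4-dimethoxy-6-(trimethylsilyloxy)phenyl]lithium | [Li]c1c(OC)cc(OC)cc1O[Si](C)(C)C | intermediate
5 | lithium 3,5-dimethoxy-2-(trimethylsilyl)phenolate | [Li+].[O-]c1cc(OC)cc(OC)c1[Si](C)(C)C | intermediate
6 | 3,5-dimethoxy-2-(trimethylsilyl)phenyl trifluoromethanesulfonate | COc1cc(OC)c([Si](C)(C)C)c(OS(=O)(=O)C(F)(F)F)c1 | intermediate
7 | 2,4-dimethoxybenzaldehyde | COc1ccc(C=O)c(OC)c1 | starting material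
8 | 2,4-dimethoxyphenyl formate | COc1ccc(OC=O)c(OC)c1 | intermediate
9 | 2,4-dimethoxyphenol | COc1ccc(O)c(OC)c1 | intermediate
10 | 1-(benzyloxy)-2,4-dimethoxybenzene | COc1ccc(OCc2ccccc2)c(OC)c1 | intermediate
11 | 1-(benzyloxy)-5-bromo-2,4-dimethoxybenzene | COc1cc(OC)c(OCc2ccccc2)cc1Br | intermediate
12 | N,2-dimethoxy-N-methylacetamide | COCC(=O)N(C)OC | starting material
13 | [5-(benzyloxy)-2,4-dimethoxyphenyl]lithium | COc1cc(OC)c(OCc2ccccc2)cc1[Li] | intermediate
14 | lithium 1-[5-(benzyloxy)-2,4-dimethoxyphenyl]-2-methoxy-1-[methoxy(methyl)amino]ethan-1-olate | COCC([O-])(N(C)OC)c1cc(OCc2ccccc2)c(OC)cc1OC.[Li+] | intermediate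
15 | 1-[5-(benzyloxy)-2,4-dimethoxyphenyl]-2-methoxyethan-1-one | COCC(=O)c1cc(OCc2ccccc2)c(OC)cc1OC | intermediate
16 | dimethyl carbonate | COC(=O)OC | starting material
17 | sodium (1E)-1-[5-(benzyloxy)-2,4-dimethoxyphenyl]-2,3-dimethoxy-3-oxoprop-1-en-1-olate | COC(=O)/C(OC)=C(\[O-])c1cc(OCc2ccccc2)c(OC)cc1OC.[Na+] | intermediate
18 | methyl 3-[5-(benzyloxy)-2,4-dimethoxyphenyl]-2-methoxy-3-oxopropanoate (racemic) | COC(=O)C(OC)C(=O)c1cc(OCc2ccccc2)c(OC)cc1OC | intermediate
19 | 3,5-dimethoxybenzyne (1,2-didehydro-3,5-dimethoxybenzene) | COC1=CC(OC)=CC#C1 | intermediate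
20 | caesium (1E)-1-[5-(benzyloxy)-2,4-dimethoxyphenyl]-2,3-dimethoxy-3-oxoprop-1-en-1-olate | COC(=O)/C(OC)=C(\[O-])c1cc(OCc2ccccc2)c(OC)cc1OC.[Cs+] | intermediate
21 | caesium 2-({(1E)-1-[5-(benzyloxy)-2,4-dimethoxyphenyl]-2,3-dimethoxy-3-oxoprop-1-en-1-yl}oxy)-4,6-dimethoxybenzen-1-ide | COC(=O)/C(OC)=C(\Oc1cc(OC)cc(OC)[c-]1)c1cc(OCc2ccccc2)c(OC)cc1OC.[Cs+] | intermediate
22 | 2-[5-(benzyloxy)-2,4-dimethoxyphenyl]-3,5,7-trimethoxy-4H-chromen-4-one | COc1cc(OC)c2c(=O)c(OC)c(-c3cc(OCc4ccccc4)c(OC)cc3OC)oc2c1 | intermediate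
23 | 2-(5-hydroxy-2,4-dimethoxyphenyl)-3,5,7-trimethoxy-4H-chromen-4-one | COc1cc(OC)c2c(=O)c(OC)c(-c3cc(O)c(OC)cc3OC)oc2c1 | target

**Step count**
Total: 9 steps. Longest linear sequence: 7 steps (7 → 23 through steps 3–9); the aryne branch adds steps 1–2.

**Steps most likely to fail**

Step 8. The enolate may attack the aryne through carbon instead of oxygen, leading to α-arylation and acyl-alkylation, or the aryl anion may be protonated before it reaches the ester; either would stop ring closure. The fallback is the Baker–Venkataraman flavone synthesis. It sets out from 1 and 11 and comes back at 22.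
- Phenol 1 would be C-acylated next to the hydroxyl with methoxyacetic acid in BF3·OEt2 at 80 °C (the boron chelate directs ortho) to give 1-(2-hydroxy-4,6-dimethoxyphenyl)-2-methoxyethan-1-one F1.
- Bromide 11 would be lithiated (n-BuLi, THF, −78 °C) and carboxylated with CO2 to 5-(benzyloxy)-2,4-dimethoxybenzoic acid F2.
- Esterification of F1 with F2 (EDC·HCl, DMAP, CH2Cl2) should give 3,5-dimethoxy-2-(methoxyacetyl)phenyl 5-(benzyloxy)-2,4-dimethoxybenzoate F3.
- Base-induced acyl shift (LiHMDS, THF, −20 °C → rt) should give 1-[5-(benzyloxy)-2,4-dimethoxyphenyl]-3-(2-hydroxy-4,6-dimethoxyphenyl)-2-methoxypropane-1,3-dione F4.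
- Cyclodehydration of F4 (TsOH, toluene, 80 °C) closes the pyranone ring and gives 22.

Step 1. Bromination may go to C4, between the two methoxyls, or run on to the dibromide, which would cut the supply of the ortho-bromo phenol. The fallback is carbamate-directed ortho-metalation. It sets out from 1 and comes back at 6, replacing steps 1 and 2.
- Phenol 1 and isopropyl isocyanate (cat. Et3N, CH2Cl2) should give 3,5-dimethoxyphenyl N-(propan-2-yl)carbamate F5.
- In-situ N-silylation (TBSOTf, TMEDA), ortho-lithiation with n-BuLi at −78 °C at the carbon flanked by the carbamate and a methoxyl, TMSCl quench and aqueous work-up should give 3,5-dimethoxy-2-(trimethylsilyl)phenyl N-(propan-2-yl)carbamate F6.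
- DBU/Et2NH in MeCN at 40 °C cleaves the carbamate to 3,5-dimethoxy-2-(trimethylsilyl)phenol F7, which is triflated in the same flask with PhNTf2 to give 6.

Step 7. The enolate may be acylated on oxygen, conversion may stall, or methoxide may cleave the product by retro-Claisen reaction. The fallback is an aldol–oxidation sequence. It sets out from 10 and comes back at 18.
- Vilsmeier–Haack formylation of 10 (POCl3, DMF) at C5 should give 5-(benzyloxy)-2,4-dimethoxybenzaldehyde F8.
- Aldol addition of the lithium enolate of methyl methoxyacetate (LDA, THF, −78 °C) should give methyl 3-[5-(benzyloxy)-2,4-dimethoxyphenyl]-3-hydroxy-2-methoxypropanoate F9 as a racemic mixture of diastereomers.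
- Dess–Martin oxidation of F9 gives 18.

**Further compounds**
F1 | step 8 | 1-(2-hydroxy-4,6-dimethoxyphenyl)-2-methoxyethan-1-one | COCC(=O)c1c(O)cc(OC)cc1OC
F2 | step 8 | 5-(benzyloxy)-2,4-dimethoxybenzoic acid | COc1cc(OC)c(OCc2ccccc2)cc1C(=O)O
F3 | step 8 | 3,5-dimethoxy-2-(methoxyacetyl)phenyl 5-(benzyloxy)-2,4-dimethoxybenzoate | COCC(=O)c1c(OC)cc(OC)cc1OC(=O)c1cc(OCc2ccccc2)c(OC)cc1OC
F4 | step 8 | 1-[5-(benzyloxy)-2,4-dimethoxyphenyl]-3-(2-hydroxy-4,6-dimethoxyphenyl)-2-methoxypropane-1,3-dione | COC(C(=O)c1c(O)cc(OC)cc1OC)C(=O)c1cc(OCc2ccccc2)c(OC)cc1OC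
F5 | step 1 | 3,5-dimethoxyphenyl N-(propan-2-yl)carbamate | COc1cc(OC)cc(OC(=O)NC(C)C)c1
F6 | step 1 | 3,5-dimethoxy-2-(trimethylsilyl)phenyl N-(propan-2-yl)carbamate | COc1cc(OC)c([Si](C)(C)C)c(OC(=O)NC(C)C)c1
F7 | step 1 | 3,5-dimethoxy-2-(trimethylsilyl)phenol | COc1cc(O)c([Si](C)(C)C)c(OC)c1
F8 | step 7 | 5-(benzyloxy)-2,4-dimethoxybenzaldehyde | COc1cc(OC)c(OCc2ccccc2)cc1C=O
F9 | step 7 | methyl 3-[5-(benzyloxy)-2,4-dimethoxyphenyl]-3-hydroxy-2-methoxypropanoate | COC(C(=O)OC)C(O)c1cc(OCc2ccccc2)c(OC)cc1OC
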